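**Retrosynthetic overview**

1. Target ⇒ macrocycle carrying C14‑O‑PMB and C15‑O‑TBS; the end game is PMB removal, allylic oxidation to the C14 enal and desilylation.
2. Ten‑membered carbocycle ⇒ acyclic triene by ring‑closing metathesis at C1=C10; the C8 ester ⇒ invertive Mitsunobu esterification of the 8‑epi alcohol with (R)‑2‑methylbutanoic acid.
3. Key disconnection C7–C8: intermolecular CrCl2‑mediated carbonyl allylation of a β,γ‑unsaturated aldehyde (C8–C10, C14) by a 3‑(bromomethyl)butenolide (C1–C7, C11–C13, C15). It sets C7 and C8 relative to C6 and creates the α‑methylene lactone.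
4. Bromolactone ⇒ (S)‑5‑(hydroxymethyl)butyrolactone (C6 from the chiral pool) by E‑selective Wittig olefination (C4=C5), then α‑selenenylation, hydroxymethylation, selenoxide elimination and bromination; aldehyde ⇒ 2‑methylenepropane‑1,3‑diol.
5. Ring order: the γ‑lactone is bought and carried throughout; the ten‑membered ring is closed last.

Assumption: atom labels follow germacrane numbering (lactone C=O = C12, exocyclic CH2 = C13, CHO = C14, CH2OH = C15); (R)‑2‑methylbutanoic acid and (S)‑5‑(hydroxymethyl)dihydrofuran‑2(3H)‑one are bought enantiopure. TBS = tert‑butyldimethylsilyl, PMB = 4‑methoxybenzyl, DMP = Dess–Martin periodinane.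

**Route**

Step 1
Reactants: 1 5‑bromopent‑1‑ene
Product: 2 (pent‑4‑en‑1‑yl)triphenylphosphonium bromide
Conditions: PPh3, MeCN, reflux, 48 h
Reagents that add atoms: triphenylphosphine, c1ccc(cc1)P(c1ccccc1)c1ccccc1
Why: SN2 quaternisation of the phosphine by an unhindered primary bromide gives the crystalline phosphonium salt.

Step 2
Reactants: 2 (pent‑4‑en‑1‑yl)triphenylphosphonium bromide
Product: 5 2‑(triphenyl‑λ5‑phosphanylidene)hex‑5‑enal, via ylide 3 (not isolated), via formylphosphonium ethoxide 4 (not isolated)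
Conditions: KOtBu, THF, 0 °C; then HCO2Et, 0 °C → rt
Reagents that add atoms: ethyl formate, CCOC=O
Why: C‑formylation of the non‑stabilised ylide by the formate ester (Claisen‑type acylation of a Wittig ylide), followed by deprotonation of the acylphosphonium by the released ethoxide, gives the isolable stabilised α‑formyl ylide.

Step 3
Reactants: 6 (5S)‑5‑(hydroxymethyl)oxolan‑2‑one
Product: 7 (2S)‑5‑oxooxolane‑2‑carbaldehyde
Conditions: DMP, pyridine, CH2Cl2, 0 °C → rt; crude used at once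
Reagents that add atoms: none
Why: Dess–Martin oxidation of the primary alcohol under buffered, near‑neutral conditions gives the aldehyde without epimerising the adjacent C6 stereocentre.

Step 4
Reactants: 7 (2S)‑5‑oxooxolane‑2‑carbaldehyde; 5 2‑(triphenyl‑λ5‑phosphanylidene)hex‑5‑enal
Product: 8 (2E)‑2‑{[(2S)‑5‑oxooxolan‑2‑yl]methylidene}hex‑5‑enal
Conditions: PhMe, 80 °C, 12 h
Reagents that add atoms: none
Why: Wittig olefination with a stabilised α‑branched formyl ylide is under thermodynamic control and places CHO trans to the lactone carbon, which is the C4=C5 geometry of the target (C15 trans to C6); the neutral conditions leave C6 intact.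

Step 5
Reactants: 8 (2E)‑2‑{[(2S)‑5‑oxooxolan‑2‑yl]methylidene}hex‑5‑enal
Product: 9 (5S)‑5‑[(1E)‑2‑(hydroxymethyl)hexa‑1,5‑dien‑1‑yl]oxolan‑2‑one
Conditions: NaBH4, CeCl3·7H2O, MeOH, −40 °C
Reagents that add atoms: none
Why: Luche reduction gives clean 1,2‑reduction of the enal to the C15 allylic alcohol, and at low temperature the γ‑lactone is not touched.

Step 6
Reactants: 9 (5S)‑5‑[(1E)‑2‑(hydroxymethyl)hexa‑1,5‑dien‑1‑yl]oxolan‑2‑one
Product: 10 (5S)‑5‑[(1E)‑2‑(TBSO‑methyl)hexa‑1,5‑dien‑1‑yl]oxolan‑2‑one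
Conditions: TBSCl, imidazole, DMF, rt
Reagents that add atoms: tert‑butyldimethylsilyl chloride, CC(C)(C)[Si](C)(C)Cl
Why: Standard silylation of the primary allylic alcohol; this group is removed only in the last step.

Step 7
Reactants: 10 (5S)‑5‑[(1E)‑2‑(TBSO‑methyl)hexa‑1,5‑dien‑1‑yl]oxolan‑2‑one
Product: 12 (5S)‑5‑[(1E)‑2‑(TBSO‑methyl)hexa‑1,5‑dien‑1‑yl]‑3‑(phenylselanyl)oxolan‑2‑one (C3 epimers), via lithium enolate 11 (not isolated)
Conditions: LiN(iPr)2, THF, −78 °C; then PhSeCl, −78 °C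
Reagents that add atoms: benzeneselenenyl chloride, Cl[Se]c1ccccc1
Why: α‑Selenenylation of the lactone enolate is much faster than addition of PhSeCl to the alkenes at −78 °C, and the C3 configuration is irrelevant because this carbon becomes sp2.

Step 8
Reactants: 12 (5S)‑5‑[(1E)‑2‑(TBSO‑methyl)hexa‑1,5‑dien‑1‑yl]‑3‑(phenylselanyl)oxolan‑2‑one
Product: 14 (5S)‑5‑[(1E)‑2‑(TBSO‑methyl)hexa‑1,5‑dien‑1‑yl]‑3‑(hydroxymethyl)‑3‑(phenylselanyl)oxolan‑2‑one (C3 epimers), via lithium enolate 13 (not isolated)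
Conditions: LiN(iPr)2, THF, −78 °C; then HCHO (gas from cracked paraformaldehyde), −78 → −20 °C; AcOH quench
Reagents that add atoms: formaldehyde, C=O
Why: Aldol addition of the selenium‑stabilised lactone enolate to monomeric formaldehyde installs C13 as a hydroxymethyl group on the quaternary α‑carbon.

Step 9
Reactants: 14 (5S)‑5‑[(1E)‑2‑(TBSO‑methyl)hexa‑1,5‑dien‑1‑yl]‑3‑(hydroxymethyl)‑3‑(phenylselanyl)oxolan‑2‑one
Product: 16 (5R)‑5‑[(1E)‑2‑(TBSO‑methyl)hexa‑1,5‑dien‑1‑yl]‑3‑(hydroxymethyl)furan‑2(5H)‑one, via selenoxide 15 (not isolated)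
Conditions: 30% H2O2, pyridine, CH2Cl2, 0 °C → rt
Reagents that add atoms: none
Why: Selenoxide syn‑elimination avoids the carbinol carbon and therefore goes into the ring to give the butenolide (the descriptor changes from S to R only because CIP priorities change).

Step 10
Reactants: 16 (5R)‑5‑[(1E)‑2‑(TBSO‑methyl)hexa‑1,5‑dien‑1‑yl]‑3‑(hydroxymethyl)furan‑2(5H)‑one
Product: 17 (5R)‑3‑(bromomethyl)‑5‑[(1E)‑2‑(TBSO‑methyl)hexa‑1,5‑dien‑1‑yl]furan‑2(5H)‑one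
Conditions: CBr4, PPh3, CH2Cl2, 0 °C
Reagents that add atoms: carbon tetrabromide, BrC(Br)(Br)Br
Why: Appel bromination converts the primary allylic alcohol to the bromide under neutral conditions that do not deprotonate the acidic γ‑position.

Step 11
Reactants: 18 2‑methylidenepropane‑1,3‑diol
Product: 19 2‑{[(4‑methoxybenzyl)oxy]methyl}prop‑2‑en‑1‑ol
Conditions: NaH (1 equiv), PMBCl, Bu4NI (cat.), THF, 0 °C → rt; diol in excess
Reagents that add atoms: 4‑methoxybenzyl chloride, COc1ccc(CCl)cc1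
Why: Williamson mono‑etherification of a symmetrical diol gives the mono‑PMB ether, separable from diol and bis‑ether.

Step 12
Reactants: 19 2‑{[(4‑methoxybenzyl)oxy]methyl}prop‑2‑en‑1‑ol
Product: 20 1‑({[2‑(bromomethyl)prop‑2‑en‑1‑yl]oxy}methyl)‑4‑methoxybenzene
Conditions: CBr4, PPh3, CH2Cl2, 0 °C
Reagents that add atoms: carbon tetrabromide, BrC(Br)(Br)Br
Why: Appel bromination of the allylic alcohol gives the allyl bromide without touching the PMB ether.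

Step 13
Reactants: 20 1‑({[2‑(bromomethyl)prop‑2‑en‑1‑yl]oxy}methyl)‑4‑methoxybenzene
Product: 22 3‑{[(4‑methoxybenzyl)oxy]methyl}but‑3‑en‑1‑ol, via allylzinc bromide 21 (not isolated)
Conditions: Zn dust, 37% aq. HCHO, THF/sat. aq. NH4Cl, rt
Reagents that add atoms: formaldehyde, C=O
Why: Aqueous Barbier allylation of formaldehyde gives the homoallylic alcohol (this CH2OH becomes C8), and the two allyl termini are equivalent so there is no regiochemical issue.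

Step 14
Reactants: 22 3‑{[(4‑methoxybenzyl)oxy]methyl}but‑3‑en‑1‑ol
Product: 23 3‑{[(4‑methoxybenzyl)oxy]methyl}but‑3‑enal
Conditions: DMP, pyridine, CH2Cl2, 0 °C, 30 min; crude used at once
Reagents that add atoms: none
Why: Buffered Dess–Martin oxidation gives the β,γ‑unsaturated aldehyde without isomerising it into conjugation.

Step 15
Reactants: 17 (5R)‑3‑(bromomethyl)‑5‑[(1E)‑2‑(TBSO‑methyl)hexa‑1,5‑dien‑1‑yl]furan‑2(5H)‑one; 23 3‑{[(4‑methoxybenzyl)oxy]methyl}but‑3‑enal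
Product: 25 (4R,5R)‑5‑[(1E)‑2‑(TBSO‑methyl)hexa‑1,5‑dien‑1‑yl]‑4‑[(1S)‑1‑hydroxy‑3‑(PMBO‑methyl)but‑3‑en‑1‑yl]‑3‑methylideneoxolan‑2‑one, via allylchromium dichloride 24 (not isolated)
Conditions: CrCl2 (3 equiv), THF, 0 °C → rt
Reagents that add atoms: none
Why: In this Nozaki–Hiyama (Barbier‑type) carbonyl allylation the allylchromium adds through its ring γ‑carbon in a chair transition state, anti to the C6 dienyl group (6,7‑trans) and, because the ring locks the γ‑substituent trans to CH2Cr, with anti topicity (8S, the C8 epimer of the target, corrected in step 16), while the double bond moves out of the ring to give the α‑methylene lactone.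

Step 16
Reactants: 25 (4R,5R)‑5‑[(1E)‑2‑(TBSO‑methyl)hexa‑1,5‑dien‑1‑yl]‑4‑[(1S)‑1‑hydroxy‑3‑(PMBO‑methyl)but‑3‑en‑1‑yl]‑3‑methylideneoxolan‑2‑one; 26 (2R)‑2‑methylbutanoic acid
Product: 27 (1R)‑1‑[(2R,3R)‑2‑[(1E)‑2‑(TBSO‑methyl)hexa‑1,5‑dien‑1‑yl]‑4‑methylidene‑5‑oxooxolan‑3‑yl]‑3‑(PMBO‑methyl)but‑3‑en‑1‑yl (2R)‑2‑methylbutanoate
Conditions: PPh3, DIAD, PhMe, 0 °C → rt
Reagents that add atoms: none
Why: Mitsunobu esterification displaces the oxyphosphonium by carboxylate in an SN2 step, inverting C8 from S to the R (8β) configuration of the target, while the acid's own stereocentre is untouched under these non‑basic conditions.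

Step 17
Reactants: 27 (1R)‑1‑[(2R,3R)‑2‑[(1E)‑2‑(TBSO‑methyl)hexa‑1,5‑dien‑1‑yl]‑4‑methylidene‑5‑oxooxolan‑3‑yl]‑3‑(PMBO‑methyl)but‑3‑en‑1‑yl (2R)‑2‑methylbutanoate
Product: 28 (3aR,4R,6E,10E,11aR)‑10‑(TBSO‑methyl)‑6‑(PMBO‑methyl)‑3‑methylidene‑2‑oxo‑2,3,3a,4,5,8,9,11a‑octahydrocyclodeca[b]furan‑4‑yl (2R)‑2‑methylbutanoate
Conditions: second‑generation Grubbs catalyst RuCl2(=CHPh)(PCy3)(H2IMes) (10 mol %), 1,4‑benzoquinone (20 mol %), PhMe (1 mM), 80 °C, slow addition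
Reagents that add atoms: none
Why: Ring‑closing metathesis between the terminal vinyl group and the 1,1‑disubstituted allylic ether closes C1=C10 with loss of ethene; the ten‑membered ring with a cis ring olefin and trans‑fused lactone favours the ring‑cis trisubstituted olefin (CIP E), and the trisubstituted and electron‑poor olefins are poor competitors.

Step 18
Reactants: 28 (3aR,4R,6E,10E,11aR)‑10‑(TBSO‑methyl)‑6‑(PMBO‑methyl)‑3‑methylidene‑2‑oxo‑2,3,3a,4,5,8,9,11a‑octahydrocyclodeca[b]furan‑4‑yl (2R)‑2‑methylbutanoate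
Product: 29 (3aR,4R,6E,10E,11aR)‑6‑(hydroxymethyl)‑10‑(TBSO‑methyl)‑3‑methylidene‑2‑oxo‑2,3,3a,4,5,8,9,11a‑octahydrocyclodeca[b]furan‑4‑yl (2R)‑2‑methylbutanoate
Conditions: DDQ, CH2Cl2/pH 7 buffer (10:1), 0 °C
Reagents that add atoms: none
Why: Oxidative PMB cleavage via the benzylic oxocarbenium ion frees only the C14 alcohol and leaves the silyl ether, esters and olefins alone.

Step 19
Reactants: 29 (3aR,4R,6E,10E,11aR)‑6‑(hydroxymethyl)‑10‑(TBSO‑methyl)‑3‑methylidene‑2‑oxo‑2,3,3a,4,5,8,9,11a‑octahydrocyclodeca[b]furan‑4‑yl (2R)‑2‑methylbutanoate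
Product: 30 (3aR,4R,6E,10E,11aR)‑6‑formyl‑10‑(TBSO‑methyl)‑3‑methylidene‑2‑oxo‑2,3,3a,4,5,8,9,11a‑octahydrocyclodeca[b]furan‑4‑yl (2R)‑2‑methylbutanoate
Conditions: DMP, pyridine, CH2Cl2, 0 °C → rt
Reagents that add atoms: none
Why: Dess–Martin oxidation of the only free (allylic) alcohol gives the C14 enal, whose geometry (C2 trans to CHO) is also the thermodynamically preferred one.

Step 20
Reactants: 30 (3aR,4R,6E,10E,11aR)‑6‑formyl‑10‑(TBSO‑methyl)‑3‑methylidene‑2‑oxo‑2,3,3a,4,5,8,9,11a‑octahydrocyclodeca[b]furan‑4‑yl (2R)‑2‑methylbutanoate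
Product: 31 (3aR,4R,6E,10E,11aR)‑6‑formyl‑10‑(hydroxymethyl)‑3‑methylidene‑2‑oxo‑2,3,3a,4,5,8,9,11a‑octahydrocyclodeca[b]furan‑4‑yl (2R)‑2‑methylbutanoate
Conditions: HF·pyridine, pyridine, THF, 0 °C → rt
Reagents that add atoms: none
Why: Buffered fluoride desilylation of the primary allylic TBS ether is mild enough for the enal, the α‑methylene lactone and the C8 ester, and gives the target.

**Compound list**

1 | 5‑bromopent‑1‑ene | C=CCCCBr | starting material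
2 | (pent‑4‑en‑1‑yl)triphenylphosphonium bromide | C=CCCC[P+](c1ccccc1)(c1ccccc1)c1ccccc1.[Br-] | intermediate
3 | triphenyl(pent‑4‑en‑1‑ylidene)‑λ5‑phosphane (ylide) | C=CCCC=P(c1ccccc1)(c1ccccc1)c1ccccc1 | intermediate
4 | (1‑formylpent‑4‑en‑1‑yl)triphenylphosphonium ethoxide | C=CCCC(C=O)[P+](c1ccccc1)(c1ccccc1)c1ccccc1.CC[O-] | intermediate
5 | 2‑(triphenyl‑λ5‑phosphanylidene)hex‑5‑enal | C=CCCC(C=O)=P(c1ccccc1)(c1ccccc1)c1ccccc1 | intermediate
6 | (5S)‑5‑(hydroxymethyl)oxolan‑2‑one | OC[C@@H]1CCC(=O)O1 | starting material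
7 | (2S)‑5‑oxooxolane‑2‑carbaldehyde | O=C[C@@H]1CCC(=O)O1 | intermediate
8 | (2E)‑2‑{[(2S)‑5‑oxooxolan‑2‑yl]methylidene}hex‑5‑enal | O=C1CC[C@@H](/C=C(/C=O)CCC=C)O1 | intermediate
9 | (5S)‑5‑[(1E)‑2‑(hydroxymethyl)hexa‑1,5‑dien‑1‑yl]oxolan‑2‑one | O=C1CC[C@@H](/C=C(/CO)CCC=C)O1 | intermediate
10 | (5S)‑5‑[(1E)‑2‑(TBSO‑methyl)hexa‑1,5‑dien‑1‑yl]oxolan‑2‑one | O=C1CC[C@@H](/C=C(/CO[Si](C)(C)C(C)(C)C)CCC=C)O1 | intermediate
11 | lithium enolate of 10 | [Li]OC1=CC[C@@H](/C=C(/CO[Si](C)(C)C(C)(C)C)CCC=C)O1 | intermediate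
12 | (5S)‑5‑[(1E)‑2‑(TBSO‑methyl)hexa‑1,5‑dien‑1‑yl]‑3‑(phenylselanyl)oxolan‑2‑one | O=C1C([Se]c2ccccc2)C[C@@H](/C=C(/CO[Si](C)(C)C(C)(C)C)CCC=C)O1 | intermediate
13 | lithium enolate of 12 | [Li]OC1=C([Se]c2ccccc2)C[C@@H](/C=C(/CO[Si](C)(C)C(C)(C)C)CCC=C)O1 | intermediate
14 | (5S)‑5‑[(1E)‑2‑(TBSO‑methyl)hexa‑1,5‑dien‑1‑yl]‑3‑(hydroxymethyl)‑3‑(phenylselanyl)oxolan‑2‑one | O=C1C(CO)([Se]c2ccccc2)C[C@@H](/C=C(/CO[Si](C)(C)C(C)(C)C)CCC=C)O1 | intermediate
15 | selenoxide of 14 | O=C1C(CO)([Se](=O)c2ccccc2)C[C@@H](/C=C(/CO[Si](C)(C)C(C)(C)C)CCC=C)O1 | intermediate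
16 | (5R)‑5‑[(1E)‑2‑(TBSO‑methyl)hexa‑1,5‑dien‑1‑yl]‑3‑(hydroxymethyl)furan‑2(5H)‑one | O=C1C(CO)=C[C@@H](/C=C(/CO[Si](C)(C)C(C)(C)C)CCC=C)O1 | intermediate
17 | (5R)‑3‑(bromomethyl)‑5‑[(1E)‑2‑(TBSO‑methyl)hexa‑1,5‑dien‑1‑yl]furan‑2(5H)‑one | O=C1C(CBr)=C[C@@H](/C=C(/CO[Si](C)(C)C(C)(C)C)CCC=C)O1 | intermediate
18 | 2‑methylidenepropane‑1,3‑diol | C=C(CO)CO | starting material
19 | 2‑{[(4‑methoxybenzyl)oxy]methyl}prop‑2‑en‑1‑ol | C=C(CO)COCc1ccc(OC)cc1 | intermediate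
20 | 1‑({[2‑(bromomethyl)prop‑2‑en‑1‑yl]oxy}methyl)‑4‑methoxybenzene | C=C(CBr)COCc1ccc(OC)cc1 | intermediate
21 | {2‑[(4‑methoxybenzyloxy)methyl]prop‑2‑en‑1‑yl}zinc bromide | C=C(C[Zn]Br)COCc1ccc(OC)cc1 | intermediate
22 | 3‑{[(4‑methoxybenzyl)oxy]methyl}but‑3‑en‑1‑ol | C=C(CCO)COCc1ccc(OC)cc1 | intermediate
23 | 3‑{[(4‑methoxybenzyl)oxy]methyl}but‑3‑enal | C=C(CC=O)COCc1ccc(OC)cc1 | intermediate
24 | allylchromium dichloride from 17 | Cl[Cr](Cl)CC1=C[C@@H](/C=C(/CO[Si](C)(C)C(C)(C)C)CCC=C)OC1=O | intermediate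
25 | (4R,5R)‑5‑[(1E)‑2‑(TBSO‑methyl)hexa‑1,5‑dien‑1‑yl]‑4‑[(1S)‑1‑hydroxy‑3‑(PMBO‑methyl)but‑3‑en‑1‑yl]‑3‑methylideneoxolan‑2‑one | C=C1C(=O)O[C@H](/C=C(/CO[Si](C)(C)C(C)(C)C)CCC=C)[C@H]1[C@@H](O)CC(=C)COCc2ccc(OC)cc2 | intermediate
26 | (2R)‑2‑methylbutanoic acid | CC[C@@H](C)C(=O)O | starting material
27 | (1R)‑1‑[(2R,3R)‑2‑[(1E)‑2‑(TBSO‑methyl)hexa‑1,5‑dien‑1‑yl]‑4‑methylidene‑5‑oxooxolan‑3‑yl]‑3‑(PMBO‑methyl)but‑3‑en‑1‑yl (2R)‑2‑methylbutanoate | C=C1C(=O)O[C@H](/C=C(/CO[Si](C)(C)C(C)(C)C)CCC=C)[C@H]1[C@H](OC(=O)[C@H](C)CC)CC(=C)COCc2ccc(OC)cc2 | intermediate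
28 | (3aR,4R,6E,10E,11aR)‑10‑(TBSO‑methyl)‑6‑(PMBO‑methyl)‑3‑methylidene‑2‑oxo‑2,3,3a,4,5,8,9,11a‑octahydrocyclodeca[b]furan‑4‑yl (2R)‑2‑methylbutanoate | C=C1C(=O)O[C@@H]2/C=C(/CO[Si](C)(C)C(C)(C)C)CC/C=C(/COCc3ccc(OC)cc3)C[C@@H](OC(=O)[C@H](C)CC)[C@@H]12 | intermediate
29 | (3aR,4R,6E,10E,11aR)‑6‑(hydroxymethyl)‑10‑(TBSO‑methyl)‑3‑methylidene‑2‑oxo‑2,3,3a,4,5,8,9,11a‑octahydrocyclodeca[b]furan‑4‑yl (2R)‑2‑methylbutanoate | C=C1C(=O)O[C@@H]2/C=C(/CO[Si](C)(C)C(C)(C)C)CC/C=C(/CO)C[C@@H](OC(=O)[C@H](C)CC)[C@@H]12 | intermediate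
30 | (3aR,4R,6E,10E,11aR)‑6‑formyl‑10‑(TBSO‑methyl)‑3‑methylidene‑2‑oxo‑2,3,3a,4,5,8,9,11a‑octahydrocyclodeca[b]furan‑4‑yl (2R)‑2‑methylbutanoate | C=C1C(=O)O[C@@H]2/C=C(/CO[Si](C)(C)C(C)(C)C)CC/C=C(/C=O)C[C@@H](OC(=O)[C@H](C)CC)[C@@H]12 | intermediate
31 | (3aR,4R,6E,10E,11aR)‑6‑formyl‑10‑(hydroxymethyl)‑3‑methylidene‑2‑oxo‑2,3,3a,4,5,8,9,11a‑octahydrocyclodeca[b]furan‑4‑yl (2R)‑2‑methylbutanoate | C=C1C(=O)O[C@@H]2/C=C(/CO)CC/C=C(/C=O)C[C@@H](OC(=O)[C@H](C)CC)[C@@H]12 | target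

**Step count and risk**

Total steps: 20. Longest linear sequence: 15 steps (1, 2, 4–10, 15–20, from 5‑bromopent‑1‑ene).

Most likely to fail, with fallbacks:

Step 15 (key allylation). The allylchromium carries a vinylogous β‑acyloxy leaving group and could open to a trienoic acid, and the β,γ‑unsaturated aldehyde is fragile. The fallback sets out from 17 and returns at 25. Bromide 17 is borylated with bis(pinacolato)diboron (Pd2(dba)3 cat., DMSO, 50 °C) to the isolable, non‑basic allylboronate (5R)‑5‑[(1E)‑2‑(TBSO‑methyl)hexa‑1,5‑dien‑1‑yl]‑3‑[(4,4,5,5‑tetramethyl‑1,3,2‑dioxaborolan‑2‑yl)methyl]furan‑2(5H)‑one F1. Thermal allylboration of aldehyde 23 with F1 (PhMe, rt → 50 °C, aqueous work‑up) goes through the same closed chair and so gives the same trans, anti adduct 25 without a free carbanionic metal species.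

Step 16 (Mitsunobu inversion). The carbinol is flanked by a ring methine, so elimination to a conjugated diene or participation by the lactone carbonyl may compete with substitution by a weakly acidic aliphatic acid. The fallback sets out from 25 and returns at 27. Alcohol 25 is converted with chloromethanesulfonyl chloride and pyridine (CH2Cl2, 0 °C) to the chloromethanesulfonate of 25 F2. This compact, highly reactive sulfonate is displaced with inversion by cesium (2R)‑2‑methylbutanoate (made from 26 and Cs2CO3) with 18‑crown‑6 in PhMe at 60–80 °C to give 27.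

Step 17 (ring‑closing metathesis). Closing a ten‑membered ring onto a 1,1‑disubstituted olefin is slow, and the α‑methylene lactone can intercept the ruthenium carbene (eight‑membered ring or oligomers). The fallback sets out from 27 and returns at 28. Me2NH (THF, 0 °C) adds to the methylene lactone to give the Michael adduct 11,13‑dihydro‑13‑(dimethylamino) derivative of 27 F3. F3 is cyclised as its tosylate salt (1 equiv TsOH) with the same ruthenium catalyst to the macrocyclic amine 11,13‑dihydro‑13‑(dimethylamino) derivative of 28 F4. MeI (MeCN, rt) gives the methiodide of F4 F5, which eliminates trimethylamine with aq. NaHCO3 to regenerate the α‑methylene lactone 28.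

**Further compounds**

F1 | step 15 | (5R)‑5‑[(1E)‑2‑(TBSO‑methyl)hexa‑1,5‑dien‑1‑yl]‑3‑[(4,4,5,5‑tetramethyl‑1,3,2‑dioxaborolan‑2‑yl)methyl]furan‑2(5H)‑one | CC1(C)OB(CC2=C[C@@H](/C=C(/CO[Si](C)(C)C(C)(C)C)CCC=C)OC2=O)OC1(C)C
F2 | step 16 | chloromethanesulfonate of 25 | C=C1C(=O)O[C@H](/C=C(/CO[Si](C)(C)C(C)(C)C)CCC=C)[C@H]1[C@@H](OS(=O)(=O)CCl)CC(=C)COCc2ccc(OC)cc2
F3 | step 17 | 11,13‑dihydro‑13‑(dimethylamino) derivative of 27 (C11 epimers) | CN(C)CC1C(=O)O[C@H](/C=C(/CO[Si](C)(C)C(C)(C)C)CCC=C)[C@H]1[C@H](OC(=O)[C@H](C)CC)CC(=C)COCc2ccc(OC)cc2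
F4 | step 17 | 11,13‑dihydro‑13‑(dimethylamino) derivative of 28 (C11 epimers) | CN(C)CC1C(=O)O[C@@H]2/C=C(/CO[Si](C)(C)C(C)(C)C)CC/C=C(/COCc3ccc(OC)cc3)C[C@@H](OC(=O)[C@H](C)CC)[C@@H]12
F5 | step 17 | methiodide of F4 | C[N+](C)(C)CC1C(=O)O[C@@H]2/C=C(/CO[Si](C)(C)C(C)(C)C)CC/C=C(/COCc3ccc(OC)cc3)C[C@@H](OC(=O)[C@H](C)CC)[C@@H]12.[I-]
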